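**Retrosynthetic overview**

1. Feature: C3 of the N–H indole carries N1' of a second indole (primed locants: N1', C2', C3', C3a', C7a', prenyl on C6'). N1' lies between aryl carbon C7a' and C2', so a glycinate on a 3-aminoindole can supply N1' and C2', and an ortho-fluorobenzaldehyde can supply C7a', C3a', C3' and the benzo ring.
2. Disconnections, backwards: C2'–H from C2'–CO2H (protodecarboxylation); both prenyl groups from aryl bromides (one double Suzuki coupling); N1'–C7a' and C2'–C3' from methyl N-(6-bromo-1-tosylindol-3-yl)glycinate 6 and 4-bromo-2-fluorobenzaldehyde 7; the glycinate from 6-bromoindole by N-tosylation, C3 nitration, reduction and N-alkylation.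
3. Ring order: the N–H indole is bought with 1; the pyrrole ring N1'–C2'–C3'–C3a'–C7a' is the only ring made (step 5).

Key step: step 5

Remark: both prenyl groups are carried as aryl bromides through nitration and the annulation and installed together afterwards. Acetyl nitrate attacks trisubstituted alkenes, prenylboronates allylate aldehydes, and a prenyl CH2 para to a formyl group is open to base-induced alkene migration.
Notation: prenyl = 3-methylbut-2-en-1-yl; tosyl (Ts) = 4-methylbenzenesulfonyl.

**Route**

Step 1
Reactants: 1 6-bromoindole
Product: 2 6-bromo-1-tosylindole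
Conditions: NaH, DMF, 0 °C; then TsCl, 0 °C to rt
Reagents that add atoms: p-toluenesulfonyl chloride, Cc1ccc(cc1)S(Cl)(=O)=O
Why: N-sulfonylation of the sodium indolide is a standard protection that blocks N1 as a nucleophile for step 5, tempers the ring for a clean C3 mononitration and later stabilises the 3-amino group.

Step 2
Reactants: 2 6-bromo-1-tosylindole
Product: 3 6-bromo-3-nitro-1-tosylindole
Conditions: fuming HNO3, Ac2O (acetyl nitrate preformed), −70 °C to rt
Reagents that add atoms: acetyl nitrate, CC(=O)O[N+](=O)[O-], made in the flask from nitric acid, O[N+](=O)[O-], and acetic anhydride, CC(=O)OC(C)=O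
Why: Electrophilic aromatic nitration of an N-sulfonylindole with acetyl nitrate should go at C3, the enamine-like carbon, while the sulfonyl group and the bromine keep the benzo ring from reacting.

Step 3
Reactants: 3 6-bromo-3-nitro-1-tosylindole
Product: 4 3-amino-6-bromo-1-tosylindole (taken on crude at once)
Conditions: Fe powder, NH4Cl, EtOH/H2O (4:1), 70 °C
Reagents that add atoms: none
Why: Béchamp-type iron reduction takes the nitro group to the amine by electron transfer and should leave the aryl bromide and the sulfonamide untouched.

Step 4
Reactants: 4 3-amino-6-bromo-1-tosylindole; 5 methyl bromoacetate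
Product: 6 methyl N-(6-bromo-1-tosylindol-3-yl)glycinate
Conditions: K2CO3, DMF, rt to 40 °C, argon
Reagents that add atoms: none
Why: SN2 N-alkylation of an arylamine by an α-bromo ester should stop after one alkylation, because the N-aryl glycinate is less nucleophilic and more hindered than the primary amine.

Step 5
Reactants: 6 methyl N-(6-bromo-1-tosylindol-3-yl)glycinate; 7 4-bromo-2-fluorobenzaldehyde
Product: 10 methyl 6-bromo-1-(6-bromo-1-tosylindol-3-yl)indole-2-carboxylate, via N-aryl glycinate aldehyde 8 (not isolated), via 3-hydroxyindoline aldol 9 (not isolated)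
Conditions: Cs2CO3, 4 Å molecular sieves, DMSO, 90 °C, argon
Reagents that add atoms: none
Why: The secondary arylamine nitrogen of 6 adds to the fluorine-bearing carbon of 7, activated by the ortho formyl group, and fluoride leaves from the Meisenheimer adduct to give 8 (bond N1'–C7a'); the glycinate CH2 of 8 is then deprotonated and adds to the aldehyde (bond C2'–C3'), and aldol 9 loses water by E1cB to the aromatic indole-2-carboxylate 10. The closest known reactions are the one-pot SNAr/aldol condensation of 2-fluorobenzaldehydes with thioglycolates to benzothiophene-2-carboxylates, its nitrogen version with N-substituted glycinates, and the base-induced cyclodehydration of N-(2-formylaryl)glycinates. The one ring formed, the pyrrole ring of the N-substituted indole, closes in a favoured 5-(enolexo)-exo-trig aldol. No stereocentre remains, since the two formed in 9 are erased by dehydration. The step needs N-arylation at C–F and not at C–Br, secured by the much faster addition at a fluorine-bearing carbon ortho to the formyl group, which also places the bromine at C6' because it sits para to the formyl-bearing carbon (the future C3a'); it needs reaction at the glycinate nitrogen only, secured by the tosyl group on the indole nitrogen; and it needs ring closure to beat intermolecular condensation, favoured by the ortho arrangement and by aromatisation. Should condensation at the aldehyde come first, intramolecular displacement of fluoride by the nitrogen would lead to the same indole.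

Step 6
Reactants: 10 methyl 6-bromo-1-(6-bromo-1-tosylindol-3-yl)indole-2-carboxylate; 11 prenylboronic acid pinacol ester (3 equiv)
Product: 14 methyl 6-prenyl-1-(6-prenyl-1-tosylindol-3-yl)indole-2-carboxylate, via monoprenyl bromide 12 (not isolated), via isomeric monoprenyl bromide 13 (not isolated)
Conditions: Pd(dppf)Cl2 (10 mol %), CsF, THF, 65 °C
Reagents that add atoms: none
Why: Double Suzuki–Miyaura sp2–sp3 coupling in which the prenyl–palladium intermediate equilibrates through its π-allyl form and should eliminate reductively from the less hindered CH2 terminus to give the linear prenyl arene at both sites, while anhydrous fluoride activation spares the methyl ester and the N-tosyl group.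

Step 7
Reactants: 14 methyl 6-prenyl-1-(6-prenyl-1-tosylindol-3-yl)indole-2-carboxylate
Product: 16 6-prenyl-1-(6-prenyl-1H-indol-3-yl)indole-2-carboxylic acid, via N-tosyl acid 15 (not isolated)
Conditions: KOH, THF/MeOH/H2O, 65 °C; then 1 M HCl to pH 4, 0 °C
Reagents that add atoms: potassium hydroxide, [K+].[OH-]
Why: Saponification of the methyl ester followed by hydroxide cleavage of the indole N–sulfonyl bond are both standard, and the prenyl groups should be inert to aqueous base at this temperature.

Step 8
Reactants: 16 6-prenyl-1-(6-prenyl-1H-indol-3-yl)indole-2-carboxylic acid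
Product: 17 6-prenyl-3-(6-prenylindol-1-yl)-1H-indole (target)
Conditions: Cu2O (10 mol %), 1,10-phenanthroline (20 mol %), NMP/quinoline (3:1), 170 °C, argon
Reagents that add atoms: none
Why: Copper-mediated protodecarboxylation, in which the copper carboxylate extrudes CO2 to a C2'-indolylcopper species that is protonated by further acid, is the classical way from indole-2-carboxylic acids to 2-unsubstituted indoles, and no aryl halide remains for copper to couple with the free N–H.

**Compound list**

1 | 6-bromoindole | Brc1ccc2cc[nH]c2c1 | starting material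
2 | 6-bromo-1-tosylindole | Cc1ccc(cc1)S(=O)(=O)n1ccc2ccc(Br)cc21 | intermediate
3 | 6-bromo-3-nitro-1-tosylindole | Cc1ccc(cc1)S(=O)(=O)n1cc([N+](=O)[O-])c2ccc(Br)cc21 | intermediate
4 | 3-amino-6-bromo-1-tosylindole | Cc1ccc(cc1)S(=O)(=O)n1cc(N)c2ccc(Br)cc21 | intermediate
5 | methyl bromoacetate | COC(=O)CBr | starting material
6 | methyl N-(6-bromo-1-tosylindol-3-yl)glycinate | COC(=O)CNc1cn(S(=O)(=O)c2ccc(C)cc2)c2cc(Br)ccc12 | intermediate
7 | 4-bromo-2-fluorobenzaldehyde | O=Cc1ccc(Br)cc1F | starting material
8 | methyl N-(5-bromo-2-formylphenyl)-N-(6-bromo-1-tosylindol-3-yl)glycinate | COC(=O)CN(c1cc(Br)ccc1C=O)c1cn(S(=O)(=O)c2ccc(C)cc2)c2cc(Br)ccc12 | intermediate (not isolated)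
9 | methyl 6-bromo-1-(6-bromo-1-tosylindol-3-yl)-3-hydroxyindoline-2-carboxylate (diastereomer mixture, both centres lost on dehydration) | COC(=O)C1C(O)c2ccc(Br)cc2N1c1cn(S(=O)(=O)c2ccc(C)cc2)c2cc(Br)ccc12 | intermediate (not isolated)
10 | methyl 6-bromo-1-(6-bromo-1-tosylindol-3-yl)indole-2-carboxylate | COC(=O)c1cc2ccc(Br)cc2n1-c1cn(S(=O)(=O)c2ccc(C)cc2)c2cc(Br)ccc12 | intermediate
11 | prenylboronic acid pinacol ester | CC(C)=CCB1OC(C)(C)C(C)(C)O1 | starting material
12 | methyl 6-bromo-1-(6-prenyl-1-tosylindol-3-yl)indole-2-carboxylate | COC(=O)c1cc2ccc(Br)cc2n1-c1cn(S(=O)(=O)c2ccc(C)cc2)c2cc(CC=C(C)C)ccc12 | intermediate (not isolated)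
13 | methyl 1-(6-bromo-1-tosylindol-3-yl)-6-prenylindole-2-carboxylate | COC(=O)c1cc2ccc(CC=C(C)C)cc2n1-c1cn(S(=O)(=O)c2ccc(C)cc2)c2cc(Br)ccc12 | intermediate (not isolated)
14 | methyl 6-prenyl-1-(6-prenyl-1-tosylindol-3-yl)indole-2-carboxylate | COC(=O)c1cc2ccc(CC=C(C)C)cc2n1-c1cn(S(=O)(=O)c2ccc(C)cc2)c2cc(CC=C(C)C)ccc12 | intermediate
15 | 6-prenyl-1-(6-prenyl-1-tosylindol-3-yl)indole-2-carboxylic acid (as its potassium salt in the flask) | OC(=O)c1cc2ccc(CC=C(C)C)cc2n1-c1cn(S(=O)(=O)c2ccc(C)cc2)c2cc(CC=C(C)C)ccc12 | intermediate (not isolated)
16 | 6-prenyl-1-(6-prenyl-1H-indol-3-yl)indole-2-carboxylic acid | OC(=O)c1cc2ccc(CC=C(C)C)cc2n1-c1c[nH]c2cc(CC=C(C)C)ccc12 | intermediate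
17 | 6-prenyl-3-(6-prenylindol-1-yl)-1H-indole | CC(C)=CCc1ccc2c(-n3ccc4ccc(CC=C(C)C)cc43)c[nH]c2c1 | target

**Step count and risks**

Total steps: 8. Longest linear sequence: 8 steps (steps 1 to 8 from 6-bromoindole; 5, 7 and 11 are bought).

Steps most likely to fail:

1. Step 5. The N-aryl glycinate nitrogen is a weak SNAr nucleophile, so N-arylation may be too slow. Intermolecular condensation at the glycinate CH2 could then win, and the fluoride and hydroxide released in the reaction could remove the tosyl group before ring formation; loss of the tosyl group after ring formation would be harmless, since step 7 removes it. The fallback forms the N1'–C3 bond directly by copper-catalysed N-arylation and sets out from 1. Suzuki coupling of 1 with 11 (Pd(dppf)Cl2, CsF, THF, 65 °C) should give 6-prenylindole F1. Part of F1 would be iodinated at C3 (I2, KOH, DMF, rt) to 3-iodo-6-prenylindole F2, which would be tosylated without storage (NaH, TsCl, DMF, 0 °C) to 3-iodo-6-prenyl-1-tosylindole F3. Ullmann–Goldberg N-arylation of F1 with F3 (CuI, trans-N,N'-dimethylcyclohexane-1,2-diamine, K3PO4, toluene, 110 °C) should give 6-prenyl-1-(6-prenyl-1-tosylindol-3-yl)indole F4. KOH in MeOH/THF at 65 °C would then remove the tosyl group, which comes back to the route at the target 17.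

2. Step 6. Reductive elimination from the tertiary terminus of the prenyl–palladium intermediate at one or both sites would give 1,1-dimethylallyl isomers that would be hard to separate, and the second coupling may stall or end in protodebromination. The fallback sets out from 10 and brings in the prenyl groups in two stages. Double Suzuki coupling with allylboronic acid pinacol ester (Pd(PPh3)4, CsF, THF, 65 °C), for which the two allyl termini are equivalent, should give methyl 6-allyl-1-(6-allyl-1-tosylindol-3-yl)indole-2-carboxylate F5. Olefin cross-metathesis of F5 with excess 2-methyl-2-butene (second-generation Grubbs catalyst, CH2Cl2, 40 °C) should then turn both allyl groups into prenyl groups and come back to the route at 14.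

3. Step 3. The free 3-aminoindole 4 may decompose by air oxidation and dimerisation during isolation, before it can be alkylated, and may be alkylated twice or at C2 in step 4. The fallback never liberates the amine and sets out from 3. Hydrogenation over sulfided platinum on carbon in EtOAc containing Boc2O should trap the amine as it forms, giving tert-butyl (6-bromo-1-tosylindol-3-yl)carbamate F6. Alkylation of F6 with 5 (Cs2CO3, DMF, rt) should give methyl N-Boc-N-(6-bromo-1-tosylindol-3-yl)glycinate F7. CF3CO2H in CH2Cl2 at 0 °C would remove the Boc group, and after neutralisation this comes back to the route at 6, taken at once into step 5.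

**Further compounds**

F1 | step 5 | 6-prenylindole | CC(C)=CCc1ccc2cc[nH]c2c1
F2 | step 5 | 3-iodo-6-prenylindole | CC(C)=CCc1ccc2c(I)c[nH]c2c1
F3 | step 5 | 3-iodo-6-prenyl-1-tosylindole | Cc1ccc(cc1)S(=O)(=O)n1cc(I)c2ccc(CC=C(C)C)cc21
F4 | step 5 | 6-prenyl-1-(6-prenyl-1-tosylindol-3-yl)indole | CC(C)=CCc1ccc2ccn(c2c1)-c1cn(S(=O)(=O)c2ccc(C)cc2)c2cc(CC=C(C)C)ccc12
F5 | step 6 | methyl 6-allyl-1-(6-allyl-1-tosylindol-3-yl)indole-2-carboxylate | COC(=O)c1cc2ccc(CC=C)cc2n1-c1cn(S(=O)(=O)c2ccc(C)cc2)c2cc(CC=C)ccc12
F6 | step 3 | tert-butyl (6-bromo-1-tosylindol-3-yl)carbamate | CC(C)(C)OC(=O)Nc1cn(S(=O)(=O)c2ccc(C)cc2)c2cc(Br)ccc12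
F7 | step 3 | methyl N-Boc-N-(6-bromo-1-tosylindol-3-yl)glycinate | COC(=O)CN(C(=O)OC(C)(C)C)c1cn(S(=O)(=O)c2ccc(C)cc2)c2cc(Br)ccc12
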